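**Retrosynthetic overview**

1. C3–OH ⇐ TBS ether; 1,10-epoxide ⇐ peripheral peracid epoxidation of the E C1=C10 alkene; α-methylene ⇐ loss of HNO2 from a C13-nitro lactone.
2. γ-Lactone and C8 epoxy ester ⇐ one Evans–Tishchenko redox esterification of a C8-hydroxy C6-ketone with (2S,3R)-2,3-dimethyloxirane-2-carbaldehyde (Sharpless epoxidation of tiglyl alcohol, then oxidation), then lactonisation through O6.
3. Key step: the ten-membered ring is made by anionic oxy-Cope ring expansion of a trans-1,6-dialkenyl cyclohexenol, not by macrocyclisation. The chair transition state fixes C1=C10 (E), keeps C4=C5 (Z) and sets C8; the enolate is intercepted by methyl (E)-3-nitroacrylate, which sets C7 and brings in C11–C13.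
4. Cyclohexenol ⇐ (Z)-2-(PMB-oxy)vinyllithium + a 4-silyloxy isopiperitenone-type enone ⇐ (S)-carvone (Luche reduction, silylation, allylic oxidation).
5. Ring order: cyclohexene (from carvone) → ten-membered carbocycle (ring expansion) → γ-lactone → ring oxirane; the side-chain oxirane is made separately.

Assumption: compounds marked "starting material" in the list are bought; ten-membered-ring compounds carry germacrane numbering (C1–C15); TBS = tert-butyldimethylsilyl, PMB = 4-methoxybenzyl.

**Route**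

Step 1
Reactants: 1 (S)-(+)-carvone
Product: 2 (1S,5S)-cis-carveol
Conditions: NaBH4, CeCl3·7H2O, MeOH, −78 → 0 °C
Reagents that add atoms: none
Why: Luche 1,2-reduction in which hydride adds axially to the half-chair carrying the isopropenyl group equatorially, so the new hydroxyl is equatorial and cis to C5 (1S, cis:trans about 95:5) while C5 is untouched.

Step 2
Reactants: 2 (1S,5S)-cis-carveol
Product: 3 (1S,5S)-cis-carveol TBS ether
Conditions: TBSCl, imidazole, DMF, rt
Reagents that add atoms: tert-butyldimethylsilyl chloride, CC(C)(C)[Si](C)(C)Cl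
Why: standard imidazole-promoted silylation of the secondary allylic alcohol, which touches no stereocentre and gives an ether that survives every later step up to the final fluoride cleavage.

Step 3
Reactants: 3 (1S,5S)-cis-carveol TBS ether
Product: 4 (4S,6S)-4-(TBSO)-3-methyl-6-(prop-1-en-2-yl)cyclohex-2-en-1-one
Conditions: CrO3, 3,5-dimethylpyrazole, CH2Cl2, −20 °C
Reagents that add atoms: chromium trioxide, O=[Cr](=O)=O
Why: chromium trioxide–dimethylpyrazole allylic oxidation attacks the only ring methylene allylic to the trisubstituted alkene, giving the γ-silyloxy enone under non-basic conditions that leave the two stereocentres (now C4 and C6, cis) untouched.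

Step 4
Reactants: 5 4-methoxybenzyl alcohol; 6 ethyl vinyl ether
Product: 7 4-methoxybenzyl vinyl ether
Conditions: Pd(OAc)2 (2 mol %), 1,10-phenanthroline (2 mol %), 6 (excess), CH2Cl2, rt
Reagents that add atoms: none
Why: palladium-catalysed transfer vinylation (transetherification) of the benzylic alcohol, driven by the excess of ethyl vinyl ether, with no stereochemistry involved.

Step 5
Reactants: 7 4-methoxybenzyl vinyl ether
Product: 9 (Z)-2-bromovinyl 4-methoxybenzyl ether, via dibromo ether 8 (not isolated)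
Conditions: Br2, CH2Cl2, −78 °C; then i-Pr2NEt, −78 → 40 °C
Reagents that add atoms: bromine, BrBr
Why: bromination–dehydrobromination in which bromine adds to the enol ether and the amine removes HBr through the α-bromo ether (oxocarbenium), the Z isomer (Br cis to O) being favoured and separated by chromatography.

Step 6
Reactants: 9 (Z)-2-bromovinyl 4-methoxybenzyl ether; 4 (4S,6S)-4-(TBSO)-3-methyl-6-(prop-1-en-2-yl)cyclohex-2-en-1-one
Product: 11 (1S,4S,6S)-4-(TBSO)-1-[(Z)-2-(PMBO)vinyl]-3-methyl-6-(prop-1-en-2-yl)cyclohex-2-en-1-ol, via vinyllithium 10 (not isolated)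
Conditions: 9, t-BuLi (2.0 equiv), Et2O, −78 °C; then 4, THF, −78 °C; H2O quench; filtration through basic alumina
Reagents that add atoms: none
Why: bromine–lithium exchange keeps the Z geometry and the vinyllithium adds 1,2 to the enone from the face anti to the adjacent C6 isopropenyl group, giving the trans-1,6-dialkenyl carbinol (new centre 1S, hydroxyl cis to isopropenyl).

Step 7
Reactants: 11 (1S,4S,6S)-4-(TBSO)-1-[(Z)-2-(PMBO)vinyl]-3-methyl-6-(prop-1-en-2-yl)cyclohex-2-en-1-ol; 12 methyl (E)-3-nitroacrylate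
Product: 15 methyl (3S,7R,8R,11RS)-3-(TBSO)-8-(PMBO)-13-nitro-6-oxogermacra-1(10)E,4Z-dien-12-oate, via potassium alkoxide 13 (not isolated), via potassium enolate 14 (not isolated)
Conditions: KN(SiMe3)2 (1.05 equiv), THF, 0 °C → rt; then 12 (1.2 equiv), −78 °C; AcOH, −78 °C
Reagents that add atoms: none
Why: anionic oxy-Cope ring expansion through the chair transition state open to the trans-dialkenyl alkoxide (both ring bonds equatorial) gives the E C1=C10 alkene, keeps the former ring alkene as Z C4=C5 and, because the Z-OPMB group sits axial, sets C8 as R relative to C3, after which the Z(O)-enolate, held by K+ between the enolate and ether oxygens so that the C8–C9 ring bond blocks its inner face, undergoes Michael addition to the nitroacrylate carbon β to the nitro group from the outer face, setting C7 as R (anti to O8, as in chelate-controlled alkylation of β-alkoxy enolates) while C11 forms as an inconsequential mixture.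

Step 8
Reactants: 15 methyl (3S,7R,8R,11RS)-3-(TBSO)-8-(PMBO)-13-nitro-6-oxogermacra-1(10)E,4Z-dien-12-oate
Product: 16 methyl (3S,7R,8R,11RS)-3-(TBSO)-8-hydroxy-13-nitro-6-oxogermacra-1(10)E,4Z-dien-12-oate
Conditions: DDQ, CH2Cl2/pH 7 buffer (10:1), 0 °C; used at once
Reagents that add atoms: none
Why: oxidative PMB ether cleavage by DDQ under buffered neutral conditions that spare the silyl ether, both alkenes, the nitro ester and the β-hydroxy ketone (no base, hence no retro-aldol or elimination) and touch no stereocentre.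

Step 9
Reactants: 17 (E)-2-methylbut-2-en-1-ol
Product: 18 [(2R,3R)-2,3-dimethyloxiran-2-yl]methanol
Conditions: Ti(OiPr)4 (10 mol %), D-(−)-diethyl tartrate (12 mol %), t-BuOOH, 4 Å MS, CH2Cl2, −20 °C
Reagents that add atoms: tert-butyl hydroperoxide, CC(C)(C)OO
Why: Sharpless asymmetric epoxidation in which D-(−)-diethyl tartrate directs oxygen to the alkene face giving the 2R,3R epoxy alcohol (mirror image of the 2S,3S product of the L-(+)-tartrate) and the E alkene geometry fixes the two methyl groups cis.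

Step 10
Reactants: 18 [(2R,3R)-2,3-dimethyloxiran-2-yl]methanol
Product: 19 (2S,3R)-2,3-dimethyloxirane-2-carbaldehyde
Conditions: Pr4N[RuO4] (5 mol %), N-methylmorpholine N-oxide, 4 Å MS, CH2Cl2, rt; used as a solution
Reagents that add atoms: none
Why: Ley–Griffith oxidation of the primary alcohol to the aldehyde under neutral conditions that spare the oxirane, with unchanged configuration (the C2 descriptor becomes S only through the change in CIP priorities).

Step 11
Reactants: 16 methyl (3S,7R,8R,11RS)-3-(TBSO)-8-hydroxy-13-nitro-6-oxogermacra-1(10)E,4Z-dien-12-oate; 19 (2S,3R)-2,3-dimethyloxirane-2-carbaldehyde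
Product: 21 (3S,6R,7R,8R,11RS)-3-(TBSO)-8-[(2S,3R)-2,3-dimethyloxirane-2-carbonyloxy]-13-nitrogermacra-1(10)E,4Z-dien-12,6-olide, via hydroxy ester 20 (not isolated)
Conditions: 19 (5 equiv), SmI2 (0.3 equiv, premixed with 19), THF, −10 °C; aq NaHCO3 work-up; then PPTS (0.2 equiv), toluene, 50 °C
Reagents that add atoms: none
Why: Proposed new method: an Evans–Tishchenko reduction in which the hemiacetal formed from the C8 hydroxyl and aldehyde 19 is bound together with the C6 ketone to trivalent samarium and transfers its hydride intramolecularly through a six-membered chair, so that C6 is reduced 1,3-anti to O8 (6R) and the oxidised hemiacetal stays as the C8 ester, after which the only free hydroxyl (C6) closes the trans-fused γ-lactone on the methyl ester, the closest known reaction type being the samarium-catalysed Evans–Tishchenko reduction of β-hydroxy ketones with simple or functionalised aldehydes in fragment couplings, here extended to an α,β-epoxy aldehyde and a macrocyclic β-hydroxy enone.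

Step 12
Reactants: 21 (3S,6R,7R,8R,11RS)-3-(TBSO)-8-[(2S,3R)-2,3-dimethyloxirane-2-carbonyloxy]-13-nitrogermacra-1(10)E,4Z-dien-12,6-olide
Product: 22 (3S,6R,7R,8R)-3-(TBSO)-8-[(2S,3R)-2,3-dimethyloxirane-2-carbonyloxy]germacra-1(10)E,4Z,11(13)-trien-12,6-olide
Conditions: DBU (1.2 equiv), CH2Cl2, 0 °C
Reagents that add atoms: none
Why: base-induced E1cB elimination of nitrous acid from the β-nitro lactone (closing stage of a nitroacrylate α-methylene lactone annulation) creates the exocyclic C11=C13 methylene and removes the stereorandom C11 centre.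

Step 13
Reactants: 22 (3S,6R,7R,8R)-3-(TBSO)-8-[(2S,3R)-2,3-dimethyloxirane-2-carbonyloxy]germacra-1(10)E,4Z,11(13)-trien-12,6-olide
Product: 23 (1R,3S,6R,7R,8R,10R)-1,10-epoxy-3-(TBSO)-8-[(2S,3R)-2,3-dimethyloxirane-2-carbonyloxy]germacra-4Z,11(13)-dien-12,6-olide
Conditions: mCPBA (1.1 equiv), NaHCO3, CH2Cl2, 0 °C
Reagents that add atoms: 3-chloroperbenzoic acid, OOC(=O)c1cccc(Cl)c1
Why: Prilezhaev epoxidation of the most electron-rich alkene (C4=C5 is deactivated by two allylic oxygens and C11=C13 is conjugated to the lactone) from the only exposed face of the E C1=C10 bond in the crown conformer, whose inner face is blocked by the ring, gives the trans-epoxide 1R,10R by stereospecific syn addition (peripheral attack on a medium ring).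

Step 14
Reactants: 23 (1R,3S,6R,7R,8R,10R)-1,10-epoxy-3-(TBSO)-8-[(2S,3R)-2,3-dimethyloxirane-2-carbonyloxy]germacra-4Z,11(13)-dien-12,6-olide
Product: 24 target CNP0268255.5
Conditions: HF·pyridine, pyridine, THF, 0 °C → rt
Reagents that add atoms: none
Why: fluoride cleavage of the secondary TBS ether with pyridine-buffered HF·pyridine, mild enough to spare both oxiranes, the glycidic ester and the α-methylene lactone, frees the C3 alcohol without touching any stereocentre.

**Compound list**

1 | (S)-(+)-carvone, (5S)-2-methyl-5-(prop-1-en-2-yl)cyclohex-2-en-1-one | CC1=CC[C@@H](CC1=O)C(C)=C | starting material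
2 | (1S,5S)-cis-carveol, (1S,5S)-2-methyl-5-(prop-1-en-2-yl)cyclohex-2-en-1-ol | CC1=CC[C@@H](C[C@@H]1O)C(C)=C | intermediate
3 | (1S,5S)-cis-carveol TBS ether | CC1=CC[C@@H](C[C@@H]1O[Si](C)(C)C(C)(C)C)C(C)=C | intermediate
4 | (4S,6S)-4-[(tert-butyldimethylsilyl)oxy]-3-methyl-6-(prop-1-en-2-yl)cyclohex-2-en-1-one (4-OTBS and 6-isopropenyl cis) | CC1=CC(=O)[C@@H](C[C@@H]1O[Si](C)(C)C(C)(C)C)C(C)=C | intermediate
5 | 4-methoxybenzyl alcohol | COc1ccc(CO)cc1 | starting material
6 | ethyl vinyl ether | CCOC=C | starting material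
7 | 4-methoxybenzyl vinyl ether | C=COCc1ccc(OC)cc1 | intermediate
8 | 1,2-dibromoethyl 4-methoxybenzyl ether (racemic, not isolated) | BrCC(Br)OCc1ccc(OC)cc1 | intermediate
9 | (Z)-2-bromovinyl 4-methoxybenzyl ether | Br/C=C\OCc1ccc(OC)cc1 | intermediate
10 | (Z)-2-[(4-methoxybenzyl)oxy]vinyllithium (not isolated) | [Li]/C=C\OCc1ccc(OC)cc1 | intermediate
11 | (1S,4S,6S)-4-[(tert-butyldimethylsilyl)oxy]-1-{(Z)-2-[(4-methoxybenzyl)oxy]vinyl}-3-methyl-6-(prop-1-en-2-yl)cyclohex-2-en-1-ol (OH, isopropenyl and OTBS all cis; the two alkenyl groups trans) | CC1=C[C@@](O)(/C=C\OCc2ccc(OC)cc2)[C@@H](C[C@@H]1O[Si](C)(C)C(C)(C)C)C(C)=C | intermediate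
12 | methyl (E)-3-nitroacrylate | COC(=O)/C=C/[N+](=O)[O-] | starting material
13 | potassium alkoxide of 11 (not isolated) | CC1=C[C@@]([O-])(/C=C\OCc2ccc(OC)cc2)[C@@H](C[C@@H]1O[Si](C)(C)C(C)(C)C)C(C)=C.[K+] | intermediate
14 | potassium (6Z)-enolate of (3S,8R)-3-(TBSO)-8-(PMBO)germacra-1(10)E,4Z-dien-6-one (C6=C7 enolate, O cis to C8; not isolated) | C1/C(C)=C/C[C@H](O[Si](C)(C)C(C)(C)C)/C(C)=C\C(\[O-])=C\[C@@H]1OCc2ccc(OC)cc2.[K+] | intermediate
15 | methyl (3S,7R,8R,11RS)-3-(TBSO)-8-(PMBO)-13-nitro-6-oxogermacra-1(10)E,4Z-dien-12-oate | O=C1/C=C(/C)[C@@H](O[Si](C)(C)C(C)(C)C)C/C=C(\C)C[C@@H](OCc2ccc(OC)cc2)[C@H]1C(C(=O)OC)C[N+](=O)[O-] | intermediate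
16 | methyl (3S,7R,8R,11RS)-3-(TBSO)-8-hydroxy-13-nitro-6-oxogermacra-1(10)E,4Z-dien-12-oate | O=C1/C=C(/C)[C@@H](O[Si](C)(C)C(C)(C)C)C/C=C(\C)C[C@@H](O)[C@H]1C(C(=O)OC)C[N+](=O)[O-] | intermediate
17 | (E)-2-methylbut-2-en-1-ol (tiglyl alcohol) | C/C=C(\C)CO | starting material
18 | [(2R,3R)-2,3-dimethyloxiran-2-yl]methanol | OC[C@@]1(C)O[C@@H]1C | intermediate
19 | (2S,3R)-2,3-dimethyloxirane-2-carbaldehyde | O=C[C@@]1(C)O[C@@H]1C | intermediate
20 | methyl (3S,6R,7S,8R,11RS)-3-(TBSO)-8-[(2S,3R)-2,3-dimethyloxirane-2-carbonyloxy]-6-hydroxy-13-nitrogermacra-1(10)E,4Z-dien-12-oate (same spatial arrangement at C7 as in 16; not isolated) | O[C@@H]1/C=C(/C)[C@@H](O[Si](C)(C)C(C)(C)C)C/C=C(\C)C[C@@H](OC(=O)[C@@]2(C)O[C@@H]2C)[C@H]1C(C(=O)OC)C[N+](=O)[O-] | intermediate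
21 | (3S,6R,7R,8R,11RS)-3-(TBSO)-8-[(2S,3R)-2,3-dimethyloxirane-2-carbonyloxy]-13-nitrogermacra-1(10)E,4Z-dien-12,6-olide (trans-fused lactone) | [O-][N+](=O)CC1C(=O)O[C@@H]2/C=C(/C)[C@@H](O[Si](C)(C)C(C)(C)C)C/C=C(\C)C[C@@H](OC(=O)[C@@]3(C)O[C@@H]3C)[C@@H]12 | intermediate
22 | (3S,6R,7R,8R)-3-(TBSO)-8-[(2S,3R)-2,3-dimethyloxirane-2-carbonyloxy]germacra-1(10)E,4Z,11(13)-trien-12,6-olide | C=C1C(=O)O[C@@H]2/C=C(/C)[C@@H](O[Si](C)(C)C(C)(C)C)C/C=C(\C)C[C@@H](OC(=O)[C@@]3(C)O[C@@H]3C)[C@@H]12 | intermediate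
23 | (1R,3S,6R,7R,8R,10R)-1,10-epoxy-3-(TBSO)-8-[(2S,3R)-2,3-dimethyloxirane-2-carbonyloxy]germacra-4Z,11(13)-dien-12,6-olide | C=C1C(=O)O[C@@H]2/C=C(/C)[C@@H](O[Si](C)(C)C(C)(C)C)C[C@H]3O[C@]3(C)C[C@@H](OC(=O)[C@@]3(C)O[C@@H]3C)[C@@H]12 | intermediate
24 | CNP0268255.5, (1R,3S,6R,7R,8R,10R)-1,10-epoxy-3-hydroxy-8-[(2S,3R)-2,3-dimethyloxirane-2-carbonyloxy]germacra-4Z,11(13)-dien-12,6-olide | C=C1C(=O)O[C@@H]2/C=C(/C)[C@@H](O)C[C@H]3O[C@]3(C)C[C@@H](OC(=O)[C@@]3(C)O[C@@H]3C)[C@@H]12 | target

**Totals and risks**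

Total step count: 14. Longest linear sequence: 10 steps (steps 1, 2, 3, 6, 7, 8, 11, 12, 13, 14).

The three steps most likely to fail are 7, 11 and 13.

Step 7 is the riskiest. The potassium enolate must survive without losing the β-alkoxide, the rearrangement may be slow without a crown ether, and the nitroacrylate may polymerise or add to the wrong enolate face. The fallback replaces the nitroacrylate annulation by a classical enolate alkylation and a late α-methylenation. It sets out from 11: the enolate 14 is generated as before but alkylated with methyl bromoacetate at −78 °C to give the C7 acetate keto ester F1. DDQ then frees the C8 alcohol as the hydroxy ketone F2. Evans–Tishchenko reduction with 19 and SmI2 gives the open hydroxy ester F3, which closes under PPTS to the saturated lactone F4. LiN(SiMe3)2 and CH2=NMe2+ I− at −78 °C give the Mannich base F5, methyl iodide gives the trimethylammonium iodide F6, and NaHCO3 eliminates trimethylamine, so the fallback comes back to the route at 22.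

Step 11 may fail because the hindered epoxy aldehyde is a poor hydride donor, or because 16 closes an 8,12-lactone before it is reduced. The fallback uses a hydroxyl-directed borohydride reduction and a separate esterification. It sets out from 16, which Me4NBH(OAc)3 in MeCN/AcOH at −30 °C (Evans–Saksena reduction) turns into the 1,3-anti diol ester F7. PPTS closes this through O6 to the C8 hydroxy lactone F8. Aldehyde 19 is oxidised with NaClO2/NaH2PO4/2-methylbut-2-ene to the epoxy acid F9. F8 and F9 are then joined with EDC·HCl and DMAP, and the fallback comes back to the route at 21.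

Step 13 may deliver oxygen to the other face of C1=C10, since the outcome depends on which ring conformer reacts, or may give some C4=C5 epoxide. The fallback uses hydroxyl-directed oxygen delivery in place of steric control. It sets out from 22, which HF·pyridine/pyridine desilylates first to the dienolide alcohol F10. VO(acac)2 (catalytic) and t-BuOOH in CH2Cl2 at 0 °C then deliver oxygen from the vanadate ester of the C3 hydroxyl to the homoallylic C1=C10 bond on the face syn to O3, which is the 1,3-syn O3/O1 relation of the target. The allylic C4=C5 bond, deactivated by the lactone oxygen, is the competing site. The fallback comes back to the route at 24.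

**Further compounds**

F1 | step 7 | methyl (3S,7R,8R)-3-(TBSO)-8-(PMBO)-6-oxo-13-norgermacra-1(10)E,4Z-dien-12-oate | O=C1/C=C(/C)[C@@H](O[Si](C)(C)C(C)(C)C)C/C=C(\C)C[C@@H](OCc2ccc(OC)cc2)[C@H]1CC(=O)OC
F2 | step 7 | methyl (3S,7R,8R)-3-(TBSO)-8-hydroxy-6-oxo-13-norgermacra-1(10)E,4Z-dien-12-oate | O=C1/C=C(/C)[C@@H](O[Si](C)(C)C(C)(C)C)C/C=C(\C)C[C@@H](O)[C@H]1CC(=O)OC
F3 | step 7 | methyl (3S,6R,7S,8R)-3-(TBSO)-8-[(2S,3R)-2,3-dimethyloxirane-2-carbonyloxy]-6-hydroxy-13-norgermacra-1(10)E,4Z-dien-12-oate | O[C@@H]1/C=C(/C)[C@@H](O[Si](C)(C)C(C)(C)C)C/C=C(\C)C[C@@H](OC(=O)[C@@]2(C)O[C@@H]2C)[C@H]1CC(=O)OC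
F4 | step 7 | (3S,6R,7R,8R)-3-(TBSO)-8-[(2S,3R)-2,3-dimethyloxirane-2-carbonyloxy]-13-norgermacra-1(10)E,4Z-dien-12,6-olide | C1C(=O)O[C@@H]2/C=C(/C)[C@@H](O[Si](C)(C)C(C)(C)C)C/C=C(\C)C[C@@H](OC(=O)[C@@]3(C)O[C@@H]3C)[C@@H]12
F5 | step 7 | (3S,6R,7R,8R,11RS)-13-(dimethylamino)-3-(TBSO)-8-[(2S,3R)-2,3-dimethyloxirane-2-carbonyloxy]germacra-1(10)E,4Z-dien-12,6-olide | CN(C)CC1C(=O)O[C@@H]2/C=C(/C)[C@@H](O[Si](C)(C)C(C)(C)C)C/C=C(\C)C[C@@H](OC(=O)[C@@]3(C)O[C@@H]3C)[C@@H]12
F6 | step 7 | trimethylammonium iodide of F5 (N-methylated at the C13 nitrogen) | C[N+](C)(C)CC1C(=O)O[C@@H]2/C=C(/C)[C@@H](O[Si](C)(C)C(C)(C)C)C/C=C(\C)C[C@@H](OC(=O)[C@@]3(C)O[C@@H]3C)[C@@H]12.[I-]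
F7 | step 11 | methyl (3S,6R,7R,8R,11RS)-3-(TBSO)-6,8-dihydroxy-13-nitrogermacra-1(10)E,4Z-dien-12-oate | O[C@@H]1/C=C(/C)[C@@H](O[Si](C)(C)C(C)(C)C)C/C=C(\C)C[C@@H](O)[C@H]1C(C(=O)OC)C[N+](=O)[O-]
F8 | step 11 | (3S,6R,7R,8R,11RS)-3-(TBSO)-8-hydroxy-13-nitrogermacra-1(10)E,4Z-dien-12,6-olide | [O-][N+](=O)CC1C(=O)O[C@@H]2/C=C(/C)[C@@H](O[Si](C)(C)C(C)(C)C)C/C=C(\C)C[C@@H](O)[C@@H]12
F9 | step 11 | (2S,3R)-2,3-dimethyloxirane-2-carboxylic acid | OC(=O)[C@@]1(C)O[C@@H]1C
F10 | step 13 | (3S,6R,7R,8R)-3-hydroxy-8-[(2S,3R)-2,3-dimethyloxirane-2-carbonyloxy]germacra-1(10)E,4Z,11(13)-trien-12,6-olide | C=C1C(=O)O[C@@H]2/C=C(/C)[C@@H](O)C/C=C(\C)C[C@@H](OC(=O)[C@@]3(C)O[C@@H]3C)[C@@H]12
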